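**Retrosynthetic overview**

1. The target is a 2,3-trans-3,4-trans flavan-3-ol (benzo ring A, catechol ring B, pyran ring C) whose C4 is bonded to pyrogallol ring E; ring E is also the 2-aryl group of a 3,7-dihydroxyflavone (benzo ring D, pyranone ring F). All phenols are freed last by hydrogenolysis of benzyl ethers.
2. Ring F comes from Algar–Flynn–Oyamada oxidation of a 2'-hydroxychalcone, itself from Claisen–Schmidt condensation of a ring E aldehyde (made from the aryl bromide) with a ring D acetophenone.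
3. Feature on which the plan rests: in ring C (O1, C2, C3, C4, C4a, C8a) the benzylic C4 that carries ring E is ortho to the O1-bearing carbon C8a of ring A, and C2 and C3 both carry oxygen. Ring C is therefore an ortho-quinone methide (O1=C8a–C4a=C4) plus a 1,2-dioxygenated alkene (C2=C3); the cuts are C3–C4 and O1–C2.
4. The diene precursor is a racemic ortho-hydroxybenzhydrol from a ring E Grignard reagent and a ring A salicylaldehyde. The dienophile is the (Z)-enol silane of the ring B alpha-benzyloxy ketone; the ketal carbon C2 is then reduced to the ether level by ionic hydrogenation.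
5. Order of ring formation: ring C (step 7), then ring F (step 11).

Key step: step 7

Assumption: one enantiomer of the phosphoric acid, chosen by trial, is taken to expose the face of the quinone methide that leads to (4S); the sense is to be confirmed on the reduced flavan.

**Route**

Step 1
Reactants: 1 5-bromo-1,2,3-trimethoxybenzene
Product: 2 5-bromobenzene-1,2,3-triol
Conditions: BBr3 (4 equiv), CH2Cl2, −78 °C → rt; then H2O
Reagents that add atoms: none
Why: Boron tribromide ether cleavage demethylates each boron-activated methyl ether by bromide attack while the aryl bromide is inert, which frees the pyrogallol for a protecting group that hydrogenolysis can remove at the end.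

Step 2
Reactants: 2 5-bromobenzene-1,2,3-triol
Product: 3 1,2,3-tris(benzyloxy)-5-bromobenzene
Conditions: BnBr (3.6 equiv), K2CO3, DMF, N2, 60 °C
Reagents that add atoms: benzyl bromide, BrCc1ccccc1
Why: Williamson ether synthesis alkylates the three phenoxides, with oxygen excluded because pyrogallol anions oxidise easily.

Step 3
Reactants: 3 1,2,3-tris(benzyloxy)-5-bromobenzene
Product: 4 3,4,5-tris(benzyloxy)-1-bromo-2-iodobenzene
Conditions: N-iodosuccinimide (1.1 equiv), CF3CO2H (0.3 equiv), MeCN, rt, dark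
Reagents that add atoms: N-iodosuccinimide, O=C1CCC(=O)N1I
Why: Electrophilic aromatic iodination occurs at the only kind of free position on the trialkoxy ring (C4 and C6 are equivalent, ortho and para to benzyloxy groups), the first iodine and the flanking bromine block a second substitution, and the pendant benzyl rings are not activated.

Step 4
Reactants: 4 3,4,5-tris(benzyloxy)-1-bromo-2-iodobenzene; 5 4-(benzyloxy)-2-hydroxybenzaldehyde
Product: 8 5-(benzyloxy)-2-{[2,3,4-tris(benzyloxy)-6-bromophenyl](hydroxy)methyl}phenol (racemic), via sodium phenolate 6 (not isolated), via arylmagnesium chloride 7 (not isolated)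
Conditions: 4 (1.3 equiv), iPrMgCl·LiCl, THF, −30 °C; then 6 (from 5 and NaH, THF, 0 °C), −30 → 0 °C; aq NH4Cl
Reagents that add atoms: none
Why: Halogen–magnesium exchange takes iodine far faster than bromine, the 2-bromoaryl Grignard reagent keeps its bromide at or below 0 °C, and its Grignard addition to the aldehyde of the phenolate gives the benzhydrol; the carbinol centre forms racemic, which is harmless because it becomes sp2 in step 7.

Step 5
Reactants: 9 1,2-bis(benzyloxy)-4-bromobenzene; 10 2-(benzyloxy)-N-methoxy-N-methylacetamide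
Product: 12 2-(benzyloxy)-1-[3,4-bis(benzyloxy)phenyl]ethan-1-one, via aryllithium 11 (not isolated)
Conditions: n-BuLi (1.05 equiv), THF, −78 °C; then 10, −78 → 0 °C; aq NH4Cl
Reagents that add atoms: none
Why: Bromine–lithium exchange followed by Weinreb ketone synthesis gives the aryl ketone without over-addition, because the chelated tetrahedral adduct survives until the quench.

Step 6
Reactants: 12 2-(benzyloxy)-1-[3,4-bis(benzyloxy)phenyl]ethan-1-one
Product: 13 (Z)-{[2-(benzyloxy)-1-[3,4-bis(benzyloxy)phenyl]ethenyl]oxy}(tert-butyl)dimethylsilane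
Conditions: t-BuMe2SiOTf (1.3 equiv), Et3N (2 equiv), CH2Cl2, 0 °C → rt
Reagents that add atoms: tert-butyldimethylsilyl trifluoromethanesulfonate, CC(C)(C)[Si](C)(C)OS(=O)(=O)C(F)(F)F
Why: Soft enolisation with a silyl triflate and a tertiary amine gives the silyl enol ether under equilibrating conditions, and the Z isomer (silyloxy cis to benzyloxy) should dominate because the E isomer suffers allylic strain between the aryl ring and the benzyloxy group.

Step 7
Reactants: 8 5-(benzyloxy)-2-{[2,3,4-tris(benzyloxy)-6-bromophenyl](hydroxy)methyl}phenol (racemic); 13 (Z)-enol silane (1.5 equiv)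
Product: 15 (2S,3S,4S)-3,7-bis(benzyloxy)-2-[3,4-bis(benzyloxy)phenyl]-4-[2,3,4-tris(benzyloxy)-6-bromophenyl]-2-[(tert-butyldimethylsilyl)oxy]chromane, via ortho-quinone methide 14 (not isolated)
Conditions: 3,3'-bis(2,4,6-triisopropylphenyl)-1,1'-binaphthyl-2,2'-diyl hydrogen phosphate (10 mol%, the enantiomer that gives 4S), 4 Å molecular sieves, toluene, −20 → 0 °C; Et3N quench, Et3N-deactivated silica
Reagents that add atoms: none
Why: The phosphoric acid protonates the carbinol of 8 and, after loss of water to the sieves, holds the (E)-quinone methide 14 by a hydrogen bond to its carbonyl oxygen; the CH(OBn) carbon of 13 attacks C4 because the charge building on the other alkene carbon is stabilised by the silyloxy oxygen and the dialkoxyphenyl ring, and the quinone methide oxygen then closes on that carbon (O1–C2) in a concerted but asynchronous inverse-electron-demand oxa-Diels–Alder reaction that restores the aromaticity of ring A. The closest known reaction type is the chiral phosphoric acid catalysed [4+2] cycloaddition of ortho-quinone methides, made in situ from ortho-hydroxybenzyl alcohols, with enol ethers, enamides and styrenes. Ring C closes as the six-membered ring of this [4+2] cycloaddition (in the stepwise limit a 6-exo-trig attack of the phenol oxygen on the silyl oxocarbenium ion). C4 (S) is fixed by the face of 14 left open in the chiral pocket of the bound phosphate; C3 (S) follows from the Z geometry of 13 and the approach with ring B endo over the diene, which places H3 and ring E cis and so gives the 3,4-trans relation; the ketal centre C2 forms suprafacially with silyloxy cis to the 3-benzyloxy group and is erased in step 8. The step needs regioselectivity for C–C bonding at the benzyloxy-bearing carbon, secured by the ketone-level silyloxy carbon that alone can carry the positive charge, diastereoselectivity, secured by the single alkene geometry, and survival of the enol silane, secured by its excess and by removal of water.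

Step 8
Reactants: 15 (2S,3S,4S)-2-silyloxy ketal
Product: 17 (2R,3S,4S)-3,7-bis(benzyloxy)-2-[3,4-bis(benzyloxy)phenyl]-4-[2,3,4-tris(benzyloxy)-6-bromophenyl]chromane, via oxocarbenium ion 16 (not isolated)
Conditions: Et3SiH (5 equiv), BF3·OEt2 (2 equiv), CH2Cl2, −78 → −30 °C; aq NaHCO3
Reagents that add atoms: none
Why: Ionic hydrogenation of a ketal, as used for 1-aryl glycosyl ketals: BF3 removes the silyloxy group to give the 2-aryl oxocarbenium ion 16, and triethylsilane delivers hydride along the axial trajectory of the half-chair in which the 3-benzyloxy and 4-aryl groups are pseudo-equatorial, so ring B ends equatorial and C2 is set R, trans to the C3 oxygen.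

Step 9
Reactants: 17 (2R,3S,4S)-flavan bromide
Product: 19 3,4,5-tris(benzyloxy)-2-{(2R,3S,4S)-3,7-bis(benzyloxy)-2-[3,4-bis(benzyloxy)phenyl]chroman-4-yl}benzaldehyde, via aryllithium 18 (not isolated)
Conditions: n-BuLi (1.2 equiv), THF, −78 °C, 15 min; then DMF (5 equiv), −78 → 0 °C; aq NH4Cl
Reagents that add atoms: N,N-dimethylformamide, CN(C)C=O
Why: Bromine–lithium exchange at −78 °C is faster than any benzylic deprotonation, and the aryllithium is formylated by DMF (Bouveault-type formylation) without touching a stereocentre.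

Step 10
Reactants: 19 ring E aldehyde; 20 1-[4-(benzyloxy)-2-hydroxyphenyl]ethan-1-one
Product: 21 (E)-1-[4-(benzyloxy)-2-hydroxyphenyl]-3-{3,4,5-tris(benzyloxy)-2-[(2R,3S,4S)-3,7-bis(benzyloxy)-2-[3,4-bis(benzyloxy)phenyl]chroman-4-yl]phenyl}prop-2-en-1-one
Conditions: KOH (50% aq, excess), EtOH/THF, rt → 40 °C; dilute HCl work-up
Reagents that add atoms: none
Why: Claisen–Schmidt condensation: the aldehyde cannot enolise, the acetophenone enolate adds and the aldol eliminates by E1cB to the conjugated E enone, and C2, C3 and C4 carry no hydrogen acidic enough to epimerise under these conditions.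

Step 11
Reactants: 21 (E)-2'-hydroxychalcone
Product: 23 7-(benzyloxy)-3-hydroxy-2-{3,4,5-tris(benzyloxy)-2-[(2R,3S,4S)-3,7-bis(benzyloxy)-2-[3,4-bis(benzyloxy)phenyl]chroman-4-yl]phenyl}-4H-chromen-4-one, via dihydroflavonol 22 (not isolated)
Conditions: H2O2 (30% aq, 6 equiv), NaOH (2 M aq), MeOH/THF, 0 °C → rt
Reagents that add atoms: hydrogen peroxide, OO
Why: Algar–Flynn–Oyamada oxidation: alkaline hydrogen peroxide oxidises the enone while the 2'-phenoxide closes on the beta carbon to give the dihydroflavonol 22, which is dehydrogenated in the same pot to the flavonol; six-membered closure is favoured over aurone formation because the acetophenone ring has no 6'-substituent.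

Step 12
Reactants: 23 octabenzyl flavonol
Product: 24 2-{2-[(2R,3S,4S)-2-(3,4-dihydroxyphenyl)-3,7-dihydroxychroman-4-yl]-3,4,5-trihydroxyphenyl}-3,7-dihydroxy-4H-chromen-4-one (CNP0381334.2)
Conditions: H2 (1 atm), Pd(OH)2/C (20 wt%), THF/MeOH 1:1, rt; work-up under argon
Reagents that add atoms: none
Why: Catalytic hydrogenolysis cleaves the eight benzyl ethers under neutral conditions at 1 atm, where the tetrasubstituted vinylogous-ester alkene of ring F and the cyclic benzylic ether and C4–aryl bonds of ring C are not reduced, so the three stereocentres are untouched.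

**Compound list**

1 | 5-bromo-1,2,3-trimethoxybenzene | COc1cc(Br)cc(OC)c1OC | starting material
2 | 5-bromobenzene-1,2,3-triol | Oc1cc(Br)cc(O)c1O | intermediate
3 | 1,2,3-tris(benzyloxy)-5-bromobenzene | Brc1cc(OCc2ccccc2)c(OCc2ccccc2)c(OCc2ccccc2)c1 | intermediate
4 | 3,4,5-tris(benzyloxy)-1-bromo-2-iodobenzene | Brc1cc(OCc2ccccc2)c(OCc2ccccc2)c(OCc2ccccc2)c1I | intermediate
5 | 4-(benzyloxy)-2-hydroxybenzaldehyde | O=Cc1ccc(OCc2ccccc2)cc1O | starting material
6 | sodium 5-(benzyloxy)-2-formylphenolate | [Na+].[O-]c1cc(OCc2ccccc2)ccc1C=O | intermediate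
7 | [2,3,4-tris(benzyloxy)-6-bromophenyl]magnesium chloride (LiCl complex) | Cl[Mg]c1c(Br)cc(OCc2ccccc2)c(OCc2ccccc2)c1OCc1ccccc1 | intermediate
8 | 5-(benzyloxy)-2-{[2,3,4-tris(benzyloxy)-6-bromophenyl](hydroxy)methyl}phenol (racemic) | OC(c1ccc(OCc2ccccc2)cc1O)c1c(Br)cc(OCc2ccccc2)c(OCc2ccccc2)c1OCc1ccccc1 | intermediate
9 | 1,2-bis(benzyloxy)-4-bromobenzene | Brc1ccc(OCc2ccccc2)c(OCc2ccccc2)c1 | starting material
10 | 2-(benzyloxy)-N-methoxy-N-methylacetamide | CON(C)C(=O)COCc1ccccc1 | starting material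
11 | [3,4-bis(benzyloxy)phenyl]lithium | [Li]c1ccc(OCc2ccccc2)c(OCc2ccccc2)c1 | intermediate
12 | 2-(benzyloxy)-1-[3,4-bis(benzyloxy)phenyl]ethan-1-one | O=C(COCc1ccccc1)c1ccc(OCc2ccccc2)c(OCc2ccccc2)c1 | intermediate
13 | (Z)-{[2-(benzyloxy)-1-[3,4-bis(benzyloxy)phenyl]ethenyl]oxy}(tert-butyl)dimethylsilane | CC(C)(C)[Si](C)(C)O/C(c1ccc(OCc2ccccc2)c(OCc2ccccc2)c1)=C\OCc1ccccc1 | intermediate
14 | (6E)-3-(benzyloxy)-6-{[2,3,4-tris(benzyloxy)-6-bromophenyl]methylidene}cyclohexa-2,4-dien-1-one | O=C1C=C(OCc2ccccc2)C=C/C1=C\c1c(Br)cc(OCc2ccccc2)c(OCc2ccccc2)c1OCc1ccccc1 | intermediate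
15 | (2S,3S,4S)-3,7-bis(benzyloxy)-2-[3,4-bis(benzyloxy)phenyl]-4-[2,3,4-tris(benzyloxy)-6-bromophenyl]-2-[(tert-butyldimethylsilyl)oxy]chromane | Brc1cc(OCc2ccccc2)c(OCc2ccccc2)c(OCc2ccccc2)c1[C@@H]1c2ccc(OCc3ccccc3)cc2O[C@](O[Si](C)(C)C(C)(C)C)(c2ccc(OCc3ccccc3)c(OCc3ccccc3)c2)[C@H]1OCc1ccccc1 | intermediate
16 | (3S,4S)-3,7-bis(benzyloxy)-2-[3,4-bis(benzyloxy)phenyl]-4-[2,3,4-tris(benzyloxy)-6-bromophenyl]-3,4-dihydrochromenylium (oxocarbenium ion) | Brc1cc(OCc2ccccc2)c(OCc2ccccc2)c(OCc2ccccc2)c1[C@@H]1c2ccc(OCc3ccccc3)cc2[O+]=C(c2ccc(OCc3ccccc3)c(OCc3ccccc3)c2)[C@H]1OCc1ccccc1 | intermediate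
17 | (2R,3S,4S)-3,7-bis(benzyloxy)-2-[3,4-bis(benzyloxy)phenyl]-4-[2,3,4-tris(benzyloxy)-6-bromophenyl]chromane | Brc1cc(OCc2ccccc2)c(OCc2ccccc2)c(OCc2ccccc2)c1[C@@H]1c2ccc(OCc3ccccc3)cc2O[C@H](c2ccc(OCc3ccccc3)c(OCc3ccccc3)c2)[C@H]1OCc1ccccc1 | intermediate
18 | {3,4,5-tris(benzyloxy)-2-[(2R,3S,4S)-3,7-bis(benzyloxy)-2-[3,4-bis(benzyloxy)phenyl]chroman-4-yl]phenyl}lithium | [Li]c1cc(OCc2ccccc2)c(OCc2ccccc2)c(OCc2ccccc2)c1[C@@H]1c2ccc(OCc3ccccc3)cc2O[C@H](c2ccc(OCc3ccccc3)c(OCc3ccccc3)c2)[C@H]1OCc1ccccc1 | intermediate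
19 | 3,4,5-tris(benzyloxy)-2-{(2R,3S,4S)-3,7-bis(benzyloxy)-2-[3,4-bis(benzyloxy)phenyl]chroman-4-yl}benzaldehyde | O=Cc1cc(OCc2ccccc2)c(OCc2ccccc2)c(OCc2ccccc2)c1[C@@H]1c2ccc(OCc3ccccc3)cc2O[C@H](c2ccc(OCc3ccccc3)c(OCc3ccccc3)c2)[C@H]1OCc1ccccc1 | intermediate
20 | 1-[4-(benzyloxy)-2-hydroxyphenyl]ethan-1-one | CC(=O)c1ccc(OCc2ccccc2)cc1O | starting material
21 | (E)-1-[4-(benzyloxy)-2-hydroxyphenyl]-3-{3,4,5-tris(benzyloxy)-2-[(2R,3S,4S)-3,7-bis(benzyloxy)-2-[3,4-bis(benzyloxy)phenyl]chroman-4-yl]phenyl}prop-2-en-1-one | O=C(/C=C/c1cc(OCc2ccccc2)c(OCc2ccccc2)c(OCc2ccccc2)c1[C@@H]1c2ccc(OCc3ccccc3)cc2O[C@H](c2ccc(OCc3ccccc3)c(OCc3ccccc3)c2)[C@H]1OCc1ccccc1)c1ccc(OCc2ccccc2)cc1O | intermediate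
22 | 7-(benzyloxy)-3-hydroxy-2-{3,4,5-tris(benzyloxy)-2-[(2R,3S,4S)-3,7-bis(benzyloxy)-2-[3,4-bis(benzyloxy)phenyl]chroman-4-yl]phenyl}chroman-4-one (trans dihydroflavonol, both diastereomers, new centres not defined) | O=C1c2ccc(OCc3ccccc3)cc2OC(c2cc(OCc3ccccc3)c(OCc3ccccc3)c(OCc3ccccc3)c2[C@@H]2c3ccc(OCc4ccccc4)cc3O[C@H](c3ccc(OCc4ccccc4)c(OCc4ccccc4)c3)[C@H]2OCc2ccccc2)C1O | intermediate
23 | 7-(benzyloxy)-3-hydroxy-2-{3,4,5-tris(benzyloxy)-2-[(2R,3S,4S)-3,7-bis(benzyloxy)-2-[3,4-bis(benzyloxy)phenyl]chroman-4-yl]phenyl}-4H-chromen-4-one | O=c1c(O)c(-c2cc(OCc3ccccc3)c(OCc3ccccc3)c(OCc3ccccc3)c2[C@@H]2c3ccc(OCc4ccccc4)cc3O[C@H](c3ccc(OCc4ccccc4)c(OCc4ccccc4)c3)[C@H]2OCc2ccccc2)oc2cc(OCc3ccccc3)ccc12 | intermediate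
24 | 2-{2-[(2R,3S,4S)-2-(3,4-dihydroxyphenyl)-3,7-dihydroxychroman-4-yl]-3,4,5-trihydroxyphenyl}-3,7-dihydroxy-4H-chromen-4-one | O=c1c(O)c(-c2cc(O)c(O)c(O)c2[C@@H]2c3ccc(O)cc3O[C@H](c3ccc(O)c(O)c3)[C@H]2O)oc2cc(O)ccc12 | target

**Step count**

Total: 12 steps. Longest linear sequence: 10 steps (steps 1, 2, 3, 4, 7, 8, 9, 10, 11, 12).

**Steps most likely to fail**

Step 7. The acid, with any water not yet taken up, may protodesilylate the enol silane faster than the quinone methide is trapped. The quinone methide may instead add to a second molecule of the benzhydrol. Facial selectivity may be low, because the enol silane offers no hydrogen-bond donor to the phosphate. Partial loss of silicon from the ketal would not matter, since step 8 passes through the same oxocarbenium ion. The fallback is the chiral-pool cationic arylation at C4 that is used for proanthocyanidins; it sets out from compound 3 and rejoins the route at 17. Purchased (+)-fustin, (2R,3R)-3,7,3',4'-tetrahydroxyflavanone, would be benzylated on its three phenols (BnBr, K2CO3, DMF) to (2R,3R)-7-(benzyloxy)-2-[3,4-bis(benzyloxy)phenyl]-3-hydroxychroman-4-one F1. Reduction with NaBH4 (MeOH/THF, 0 °C) should give (2R,3S,4R)-7-(benzyloxy)-2-[3,4-bis(benzyloxy)phenyl]chromane-3,4-diol F2, and both hydroxyls would be benzylated (NaH, BnBr, DMF) to (2R,3S,4R)-3,4,7-tris(benzyloxy)-2-[3,4-bis(benzyloxy)phenyl]chromane F3. Me3SiOTf (CH2Cl2, −78 → −20 °C) would then ionise the 4-benzyloxy group in the presence of an excess of 3, which attacks C4 through its only free activated position and trans to the 3-benzyloxy group, as flavan-4-yl cations of the 2,3-trans series normally do; this should give 17 directly.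

Step 4. The 2-bromoaryl Grignard reagent may lose magnesium halide to an aryne on warming. Alternatively the doubly ortho-substituted nucleophile may add so slowly to the electron-rich phenolate aldehyde that it is only protonated on work-up. The fallback reverses the polarity; it sets out from 3 and rejoins at 8. Rieche formylation of 3 (Cl2CHOCH3, SnCl4, CH2Cl2, −40 → 0 °C) at its only free ring position should give 2,3,4-tris(benzyloxy)-6-bromobenzaldehyde F4. Purchased 3-(benzyloxy)phenol would be converted with EtMgBr (Et2O, then toluene) into bromomagnesium 3-(benzyloxy)phenoxide F5. Its ortho carbon para to the benzyloxy group adds to magnesium-bound F4 through a six-membered chelate (ortho-selective hydroxyalkylation of a magnesium phenoxide, toluene/CH2Cl2, rt) to give 8.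

Step 11. The phenoxide may close on the alpha carbon to give the aurone, or the oxidation may stall at the dihydroflavonol because the twisted, ortho-substituted ring E hinders the enone. The fallback separates ring closure from hydroxylation; it sets out from 21 and rejoins at 23. Oxidative cyclisation of 21 with catalytic I2 in DMSO (110 °C) should give the flavone 7-(benzyloxy)-2-{3,4,5-tris(benzyloxy)-2-[(2R,3S,4S)-3,7-bis(benzyloxy)-2-[3,4-bis(benzyloxy)phenyl]chroman-4-yl]phenyl}-4H-chromen-4-one F6. Dimethyldioxirane (acetone/CH2Cl2, 0 °C) would epoxidise its 2,3-double bond to the flavone 2,3-epoxide F7, and catalytic p-toluenesulfonic acid would isomerise the epoxide to the 3-hydroxyflavone 23.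

**Further compounds**

F1 | step 7 | (2R,3R)-7-(benzyloxy)-2-[3,4-bis(benzyloxy)phenyl]-3-hydroxychroman-4-one | O=C1c2ccc(OCc3ccccc3)cc2O[C@H](c2ccc(OCc3ccccc3)c(OCc3ccccc3)c2)[C@H]1O
F2 | step 7 | (2R,3S,4R)-7-(benzyloxy)-2-[3,4-bis(benzyloxy)phenyl]chromane-3,4-diol | O[C@@H]1c2ccc(OCc3ccccc3)cc2O[C@H](c2ccc(OCc3ccccc3)c(OCc3ccccc3)c2)[C@H]1O
F3 | step 7 | (2R,3S,4R)-3,4,7-tris(benzyloxy)-2-[3,4-bis(benzyloxy)phenyl]chromane | c1ccccc1CO[C@@H]1c2ccc(OCc3ccccc3)cc2O[C@H](c2ccc(OCc3ccccc3)c(OCc3ccccc3)c2)[C@H]1OCc1ccccc1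
F4 | step 4 | 2,3,4-tris(benzyloxy)-6-bromobenzaldehyde | O=Cc1c(Br)cc(OCc2ccccc2)c(OCc2ccccc2)c1OCc1ccccc1
F5 | step 4 | bromomagnesium 3-(benzyloxy)phenoxide | Br[Mg]Oc1cccc(OCc2ccccc2)c1
F6 | step 11 | 7-(benzyloxy)-2-{3,4,5-tris(benzyloxy)-2-[(2R,3S,4S)-3,7-bis(benzyloxy)-2-[3,4-bis(benzyloxy)phenyl]chroman-4-yl]phenyl}-4H-chromen-4-one | O=c1cc(-c2cc(OCc3ccccc3)c(OCc3ccccc3)c(OCc3ccccc3)c2[C@@H]2c3ccc(OCc4ccccc4)cc3O[C@H](c3ccc(OCc4ccccc4)c(OCc4ccccc4)c3)[C@H]2OCc2ccccc2)oc2cc(OCc3ccccc3)ccc12
F7 | step 11 | 2,3-epoxide of flavone F6 (both diastereomers, epoxide centres not defined) | O=C1c2ccc(OCc3ccccc3)cc2OC2(c3cc(OCc4ccccc4)c(OCc4ccccc4)c(OCc4ccccc4)c3[C@@H]3c4ccc(OCc5ccccc5)cc4O[C@H](c4ccc(OCc5ccccc5)c(OCc5ccccc5)c4)[C@H]3OCc3ccccc3)OC12
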